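**Setting out.** I wanted a ceiling. The flasks differ in temperature, so I asked how much of the spent substrate can reach target at all.

| flask | substrate | first nucleophile | second nucleophile | temperature | remark | time |
|---|---|---|---|---|---|---|
| alder | 10 mM | 15 mM | 5 mM | −20 °C | run made earlier |  |
| elm | 10 mM | 15 mM | 20 mM | 5 °C | run made earlier |  |
| oak | 15 mM | 15 mM | 10 mM | −20 °C | run made earlier |  |
| Thursday's | 10 mM | 15.0 mM | 10.0 mM | −15 °C |  | 30 min |
| Tuesday's | 10 mM | 15.0 mM | 10.0 mM | 5 °C |  | 30 min |
| Saturday's | 10 mM | 15.0 mM | 10.0 mM | 25 °C |  | 30 min |

| run | time / min | target / % |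
|---|---|---|
| alder | 2.50 | 0.2 |
| alder | 4.00 | 0.4 |
| alder | 6.00 | 0.3 |
| alder | 8.00 | 0.8 |
| alder | 12.0 | 1.1 |
| alder | 20.0 | 1.4 |
| alder | 30.0 | 2.3 |
| elm | 1.33 | 1.7 |
| elm | 3.00 | 2.5 |
| elm | 4.00 | 3.5 |
| elm | 6.00 | 4.8 |
| elm | 8.00 | 6.0 |
| elm | 10.0 | 6.6 |
| elm | 12.0 | 7.5 |
| oak | 6.00 | 0.1 |
| oak | 12.0 | 0.4 |
| oak | 20.0 | 1.3 |
| oak | 25.0 | 1.6 |
| oak | 30.0 | 1.4 |

(each reading ± 0.3 percentage points)



- the flask with the highest amount of target, in percent of the substrate charged ("all alike" if they lie within 1.5 percentage points) (Thursday's / Tuesday's / Saturday's / all alike)
- final target, as a percentage of the substrate charged, in Thursday's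
- final target, as a percentage of the substrate charged, in Tuesday's
- final target, as a percentage of the substrate charged, in Saturday's

**Lower bound.** In the elm run, target rose 4.8% in the first 6.00 min and 2.7 percentage points in the next equal stretch. Treating the gains as a falling series, as first-order loss of substrate gives, I summed them to 11.0%, a reading that carries the scatter. I took the sharing-out among competitors as instantaneous (steady state). The new flasks hold half of elm's second nucleophile, so their share should not lie below that figure.

**Upper bound.** With the other routes held, halving a competitor at most doubles the share, which gave 21.9%, twice elm's figure.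

**Tightening.** Alder and oak share a temperature and differ in second nucleophile and in substrate, and I took the substrate's difference to cancel in percent of the charge. Summed over their common reading times, oak gave 0.627 of alder's target. If the share goes as one over (w + c(second nucleophile)), then w = 3.42 mM. I assumed that w also held at elm's temperature. Scaling elm to c(second nucleophile) = 10.0 mM gave 19.1%, the capture share: target made per substrate spent, a selectivity. My bracket for the share of spent substrate that becomes target ran from 11.0% to 19.1%; it reads as percent of the charge where the substrate is spent and the target made has stayed.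

**The forecast.** It named Tuesday's, with 3% for Thursday's, 11% for Tuesday's and 9% for Saturday's, the last ranging from 4% to 17%. On Saturday's it wrote “its height depends on selectivity, which is unknown”. Its Saturday's figure, for a flask in which it expected the plateau quickly, stood below my bracket.

**The result.** The flasks gave 3.26% on Thursday's, 13.4% on Tuesday's and 0.0308% on Saturday's, so Tuesday's led. The forecast stood 9 points too high on Saturday's.

    substrate → intermediate (k = 0.0150 s⁻¹, Ea = 79.0 kJ mol⁻¹)
    first nucleophile + intermediate → target (k = 320 M⁻¹ s⁻¹, Ea = 43.0 kJ mol⁻¹)
    second nucleophile + intermediate → other capture product (k = 1200 M⁻¹ s⁻¹, Ea = 37.0 kJ mol⁻¹)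
    intermediate → solvolysis product (k = 11.0 s⁻¹, Ea = 59.0 kJ mol⁻¹)
    target → over-reaction product (k = 0.00370 s⁻¹, Ea = 88.0 kJ mol⁻¹)
    (constants at 25 °C)

**Target lost.** The largest single effect on Saturday's target was the step from target to over-reaction product: the same run without that step ends at 18.0% instead of 0.0308%. Saturday's target plus over-reaction product comes to 18.0%, under the capture share, with substrate at 0%. On the repeat of Saturday's at 10 °C, the capture share less 10.8% of over-reaction product leaves 8.30% for target, and that flask holds 8.93%.

The data were generated by integration for substances that don't exist; the scatter is artificial.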